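**Retrosynthetic overview**
- **Feature.** Ring A of unit 1 (C4a, C5, C6, C7, C8, C8a) carries O1, O5 and O7 in a 1,3,5 (phloroglucinol) pattern. Written as a 3,5-dimethoxyphenyl ether, its two carbons ortho to O1 are equivalent. The C5 methoxy group ends up peri to C4=O, so it alone can later be cleaved by chelation.
- **Last cuts.** BCl3 removes four benzyl ethers and the C5 methyl ether. Before that, C4–C4a is disconnected (intramolecular Friedel–Crafts acylation), which opens ring C to a (Z)-3-(3,5-dimethoxyphenoxy)-2,3-diarylacrylic acid that already holds ring E and unit 2 on C3.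
- **The acid.** It comes from a tert-butyl arylacetate by C-aroylation (C2–C3), Z-enol triflate formation, phenoxide addition–elimination (C2–O1) and acidolysis.
- **The arylacetate.** It comes from a 3'-bromoflavone by Negishi–Reformatsky coupling. The bromoflavone comes from a chalcone of dibenzylated phloroacetophenone and 4-benzyloxy-3-bromobenzaldehyde.
- **Ring order.** The pyranone ring of unit 2 closes first (step 4) and ring C of unit 1 last (step 10). All benzene rings are bought.

Key step: step 10

Assumption: the target SMILES carries no stereodescriptor, so the hindered C3–aryl axis is treated as stereochemically undefined and no control over it is attempted.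

Shorthand: Ar(E) = 2-(benzyloxy)-5-[5,7-bis(benzyloxy)-4-oxo-4H-chromen-2-yl]phenyl, that is ring E carrying benzyl-protected unit 2. Ring B is the 4-oxygenated phenyl group on C2 of unit 1.

**Step 1**
Reactants: 1 2,4,6-trihydroxyacetophenone
Product: 2 1-[2,4-bis(benzyloxy)-6-hydroxyphenyl]ethanone
Conditions: BnBr (2.1 equiv), K2CO3 (2.5 equiv), DMF, 70 °C
Reagents that add atoms: benzyl bromide, BrCc1ccccc1
Why: Williamson etherification in which two equivalents of benzyl bromide take the C4 hydroxyl and one of the two equivalent ortho hydroxyls, while the last hydroxyl is hydrogen-bonded to the acetyl oxygen and is alkylated far more slowly.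

**Step 2**
Reactants: 3 3-bromo-4-hydroxybenzaldehyde
Product: 4 4-(benzyloxy)-3-bromobenzaldehyde
Conditions: BnBr (1.1 equiv), K2CO3, DMF, rt
Reagents that add atoms: benzyl bromide, BrCc1ccccc1
Why: Williamson etherification of an acidic para-formylphenol, with the aldehyde and the aryl bromide inert to K2CO3.

**Step 3**
Reactants: 2 1-[2,4-bis(benzyloxy)-6-hydroxyphenyl]ethanone; 4 4-(benzyloxy)-3-bromobenzaldehyde
Product: 5 (E)-1-[2,4-bis(benzyloxy)-6-hydroxyphenyl]-3-[4-(benzyloxy)-3-bromophenyl]prop-2-en-1-one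
Conditions: KOH (50% aq.), EtOH–THF, rt; then dilute HCl
Reagents that add atoms: none
Why: Claisen–Schmidt condensation in which the methyl ketone enolate adds to the non-enolisable aldehyde and E1cB loss of water gives the conjugated E-alkene as the thermodynamic product, the benzyl ethers and the aryl bromide being stable to hydroxide.

**Step 4**
Reactants: 5 the 2'-hydroxychalcone
Product: 6 5,7-bis(benzyloxy)-2-[4-(benzyloxy)-3-bromophenyl]-4H-chromen-4-one
Conditions: I2 (0.1 equiv), DMSO, 130 °C; aq. Na2S2O3 work-up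
Reagents that add atoms: none
Why: Iodine-catalysed oxidative cyclisation of a 2'-hydroxychalcone, the standard flavone closure (6-endo attack of the phenol oxygen on the enone and dehydrogenation, DMSO re-oxidising HI), with iodine kept catalytic so that neither iodination at C6/C8 nor HI cleavage of the benzyl ethers competes.

**Step 5**
Reactants: 6 the 3'-bromoflavone; 7 (2-tert-butoxy-2-oxoethyl)zinc bromide (commercial solution in THF)
Product: 8 tert-butyl 2-{2-(benzyloxy)-5-[5,7-bis(benzyloxy)-4-oxo-4H-chromen-2-yl]phenyl}acetate, that is Ar(E)CH2CO2tBu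
Conditions: Pd2(dba)3 (2.5 mol %), XPhos (10 mol %), THF, 65 °C
Reagents that add atoms: none
Why: Negishi-type α-arylation with a Reformatsky reagent, in which the aryl bromide adds oxidatively to zerovalent palladium, the neutral zinc enolate transmetalates and reductive elimination forms the aryl–CH2 bond, while this weakly basic nucleophile leaves the vinylogous-ester carbonyl of the chromone untouched.

**Step 6**
Reactants: 8 Ar(E)CH2CO2tBu; 9 4-(benzyloxy)benzoyl chloride
Product: 10 tert-butyl 2-Ar(E)-3-[4-(benzyloxy)phenyl]-3-oxopropanoate (racemic)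
Conditions: LiN(SiMe3)2 (2.2 equiv), THF, −78 °C; then 9 (1.05 equiv), −78 → 0 °C; aq. NH4Cl
Reagents that add atoms: none
Why: Crossed Claisen-type C-acylation of an ester enolate, in which LiN(SiMe3)2 removes only the benzylic ester proton, the tert-butyl group suppresses self-condensation, the second equivalent of base stores the more acidic product as its enolate, and the new C-alpha stereocentre forms racemic and disappears in step 7.

**Step 7**
Reactants: 10 the β-keto ester
Product: 11 tert-butyl (Z)-2-Ar(E)-3-[4-(benzyloxy)phenyl]-3-{[(trifluoromethyl)sulfonyl]oxy}prop-2-enoate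
Conditions: LiOSO2CF3 (2 equiv), Et3N (1.3 equiv), (CF3SO2)2O (1.15 equiv), CH2Cl2, −78 → 0 °C
Reagents that add atoms: trifluoromethanesulfonic anhydride, O=S(=O)(OS(=O)(=O)C(F)(F)F)C(F)(F)F
Why: O-sulfonylation of a β-keto ester enolate (enol triflate formation), in which lithium bridges the enolate oxygen and the ester carbonyl so that the triflyloxy and ester groups end up cis, that is Z.

**Step 8**
Reactants: 11 the Z-enol triflate; 12 3,5-dimethoxyphenol
Product: 13 tert-butyl (Z)-2-Ar(E)-3-[4-(benzyloxy)phenyl]-3-(3,5-dimethoxyphenoxy)prop-2-enoate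
Conditions: Cs2CO3 (1.5 equiv), DMF, rt → 50 °C
Reagents that add atoms: none
Why: Nucleophilic vinylic substitution by addition–elimination, as in the classical phenoxide/β-haloacrylate route to 3-aryloxyacrylates, in which the phenoxide adds to the ester-activated β-carbon and triflate leaves from the ester enolate, normally with retention so that aryloxy and ester stay cis, and no hydrogen is available for a competing elimination.

**Step 9**
Reactants: 13 the tert-butyl 3-aryloxyacrylate
Product: 14 (Z)-2-Ar(E)-3-[4-(benzyloxy)phenyl]-3-(3,5-dimethoxyphenoxy)prop-2-enoic acid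
Conditions: CF3CO2H (20 vol %) in dry CH2Cl2, 0 °C → rt; toluene azeotrope
Reagents that add atoms: none
Why: Acidolysis of a tert-butyl ester by alkyl–oxygen fission (AAL1), which needs no attack on the crowded carbonyl and spares the β-aryloxyacrylate and the pyranone of unit 2 from hydroxide, while the cold anhydrous medium holds back benzyl ether loss and decarboxylation.

**Step 10**
Reactants: 14 the (Z)-3-aryloxy-2,3-diarylacrylic acid
Product: 16 3-{2-(benzyloxy)-5-[5,7-bis(benzyloxy)-4-oxo-4H-chromen-2-yl]phenyl}-2-[4-(benzyloxy)phenyl]-5,7-dimethoxy-4H-chromen-4-one, via mixed trifluoroacetic anhydride 15 (not isolated)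
Conditions: (CF3CO)2O (5 equiv), CH2Cl2, 0 °C → rt; aq. NaHCO3
Reagents that add atoms: trifluoroacetic anhydride, O=C(OC(=O)C(F)(F)F)C(F)(F)F (its trifluoroacetyl group is held only by intermediate 15 and leaves again on ring closure)
Why: Trifluoroacetic anhydride turns the acid into mixed anhydride 15, whose acyl carbon (as the anhydride or as the acylium ion conjugated with the aryl enol ether) is attacked by an ortho carbon of the 3,5-dimethoxyphenoxy ring, and proton loss from the arenium ion completes the C4–C4a bond; this is the intramolecular Friedel–Crafts acylation of a 3-aryloxyacrylic acid (Ruhemann-type chromone synthesis), used in the same way for xanthones from 2-aryloxybenzoic acids. Ring C closes in a 6-exo-trig mode at the activated carbonyl, which requires the carboxyl and aryloxy groups to be cis on the alkene. That geometry is delivered by steps 7 and 8, and any E isomer can drain into the Z series because the liberated trifluoroacetic acid protonates the push-pull alkene reversibly at C-alpha. Regioselectivity needs no control, since the two carbons ortho to the ether oxygen are related by symmetry, each being para to one methoxy group and ortho to the other, so both give the same 5,7-dimethoxychromone. Chemoselectivity rests on the much higher nucleophilicity of this trioxygenated ring compared with ring B (its ortho carbons are meta to the benzyloxy group, which disfavours indenone formation) and on the absence of a strong Lewis acid, which leaves the four benzyl ethers in place. No stereocentre is formed.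

**Step 11**
Reactants: 16 the 5-O-methyl tetra-O-benzyl biflavone
Product: 17 3-[5-(5,7-dihydroxy-4-oxo-4H-chromen-2-yl)-2-hydroxyphenyl]-5-hydroxy-2-(4-hydroxyphenyl)-7-methoxy-4H-chromen-4-one (target)
Conditions: BCl3 (1 M in CH2Cl2, 12 equiv), pentamethylbenzene (12 equiv), CH2Cl2, −78 → 0 °C; then H2O
Reagents that add atoms: none
Why: Lewis-acid ether cleavage in which BCl3 ionises the aryl benzyl ethers at low temperature with pentamethylbenzene as a non-basic trap for benzyl cations, and on warming cleaves only the C5 methyl ether, because boron chelated between C4=O and O5 activates that methyl group towards chloride, whereas the unchelated C7 methoxy group is inert to BCl3 under these conditions.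

**Compound list**
1 | 2,4,6-trihydroxyacetophenone | CC(=O)c1c(O)cc(O)cc1O | starting material
2 | 1-[2,4-bis(benzyloxy)-6-hydroxyphenyl]ethanone | CC(=O)c1c(O)cc(OCc2ccccc2)cc1OCc1ccccc1 | intermediate
3 | 3-bromo-4-hydroxybenzaldehyde | O=Cc1ccc(O)c(Br)c1 | starting material
4 | 4-(benzyloxy)-3-bromobenzaldehyde | O=Cc1ccc(OCc2ccccc2)c(Br)c1 | intermediate
5 | (E)-1-[2,4-bis(benzyloxy)-6-hydroxyphenyl]-3-[4-(benzyloxy)-3-bromophenyl]prop-2-en-1-one | O=C(/C=C/c1ccc(OCc2ccccc2)c(Br)c1)c1c(O)cc(OCc2ccccc2)cc1OCc1ccccc1 | intermediate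
6 | 5,7-bis(benzyloxy)-2-[4-(benzyloxy)-3-bromophenyl]-4H-chromen-4-one | O=c1cc(-c2ccc(OCc3ccccc3)c(Br)c2)oc2cc(OCc3ccccc3)cc(OCc3ccccc3)c12 | intermediate
7 | (2-tert-butoxy-2-oxoethyl)zinc bromide | CC(C)(C)OC(=O)C[Zn]Br | starting material
8 | tert-butyl 2-{2-(benzyloxy)-5-[5,7-bis(benzyloxy)-4-oxo-4H-chromen-2-yl]phenyl}acetate | CC(C)(C)OC(=O)Cc1cc(-c2cc(=O)c3c(OCc4ccccc4)cc(OCc4ccccc4)cc3o2)ccc1OCc1ccccc1 | intermediate
9 | 4-(benzyloxy)benzoyl chloride | O=C(Cl)c1ccc(OCc2ccccc2)cc1 | starting material
10 | tert-butyl 2-{2-(benzyloxy)-5-[5,7-bis(benzyloxy)-4-oxo-4H-chromen-2-yl]phenyl}-3-[4-(benzyloxy)phenyl]-3-oxopropanoate (racemic) | CC(C)(C)OC(=O)C(C(=O)c1ccc(OCc2ccccc2)cc1)c1cc(-c2cc(=O)c3c(OCc4ccccc4)cc(OCc4ccccc4)cc3o2)ccc1OCc1ccccc1 | intermediate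
11 | tert-butyl (Z)-2-{2-(benzyloxy)-5-[5,7-bis(benzyloxy)-4-oxo-4H-chromen-2-yl]phenyl}-3-[4-(benzyloxy)phenyl]-3-{[(trifluoromethyl)sulfonyl]oxy}prop-2-enoate | CC(C)(C)OC(=O)/C(c1cc(-c2cc(=O)c3c(OCc4ccccc4)cc(OCc4ccccc4)cc3o2)ccc1OCc1ccccc1)=C(\OS(=O)(=O)C(F)(F)F)c1ccc(OCc2ccccc2)cc1 | intermediate
12 | 3,5-dimethoxyphenol | COc1cc(O)cc(OC)c1 | starting material
13 | tert-butyl (Z)-2-{2-(benzyloxy)-5-[5,7-bis(benzyloxy)-4-oxo-4H-chromen-2-yl]phenyl}-3-[4-(benzyloxy)phenyl]-3-(3,5-dimethoxyphenoxy)prop-2-enoate | CC(C)(C)OC(=O)/C(c1cc(-c2cc(=O)c3c(OCc4ccccc4)cc(OCc4ccccc4)cc3o2)ccc1OCc1ccccc1)=C(\Oc1cc(OC)cc(OC)c1)c1ccc(OCc2ccccc2)cc1 | intermediate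
14 | (Z)-2-{2-(benzyloxy)-5-[5,7-bis(benzyloxy)-4-oxo-4H-chromen-2-yl]phenyl}-3-[4-(benzyloxy)phenyl]-3-(3,5-dimethoxyphenoxy)prop-2-enoic acid | OC(=O)/C(c1cc(-c2cc(=O)c3c(OCc4ccccc4)cc(OCc4ccccc4)cc3o2)ccc1OCc1ccccc1)=C(\Oc1cc(OC)cc(OC)c1)c1ccc(OCc2ccccc2)cc1 | intermediate
15 | mixed anhydride of acid 14 and trifluoroacetic acid (Z) | O=C(OC(=O)C(F)(F)F)/C(c1cc(-c2cc(=O)c3c(OCc4ccccc4)cc(OCc4ccccc4)cc3o2)ccc1OCc1ccccc1)=C(\Oc1cc(OC)cc(OC)c1)c1ccc(OCc2ccccc2)cc1 | intermediate (not isolated)
16 | 3-{2-(benzyloxy)-5-[5,7-bis(benzyloxy)-4-oxo-4H-chromen-2-yl]phenyl}-2-[4-(benzyloxy)phenyl]-5,7-dimethoxy-4H-chromen-4-one | COc1cc(OC)c2c(=O)c(-c3cc(-c4cc(=O)c5c(OCc6ccccc6)cc(OCc6ccccc6)cc5o4)ccc3OCc3ccccc3)c(-c3ccc(OCc4ccccc4)cc3)oc2c1 | intermediate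
17 | 3-[5-(5,7-dihydroxy-4-oxo-4H-chromen-2-yl)-2-hydroxyphenyl]-5-hydroxy-2-(4-hydroxyphenyl)-7-methoxy-4H-chromen-4-one | COc1cc(O)c2c(=O)c(-c3cc(-c4cc(=O)c5c(O)cc(O)cc5o4)ccc3O)c(-c3ccc(O)cc3)oc2c1 | target

Total step count: 11
Longest linear sequence: 10 steps (1 → 2 → 5 → 6 → 8 → 10 → 11 → 13 → 14 → 16 → 17)

**Steps most likely to fail**

**Step 8.**
- The phenoxide may attack sulfur instead of carbon; this triflyl transfer would only regenerate the enolate of 10.
- Addition to a tetrasubstituted β-carbon that also carries a para-benzyloxyphenyl donor may be slow.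
- The ambident phenoxide may react through carbon.

The fallback replaces attack on the β-carbon by a cross-coupling. It sets out from 11 and 12. A zerovalent palladium catalyst (Pd2(dba)3, 2-di-tert-butylphosphino-2',4',6'-triisopropylbiphenyl, K3PO4, toluene, 90 °C) should insert into the vinyl C–O(triflate) bond and form the vinyl–OAr bond by reductive elimination, the known palladium-catalysed aryl enol ether synthesis from vinyl triflates. The phenoxide concentration stays low in the non-polar medium. The fallback comes back to the route at 13 and makes no new compound.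

**Step 10.**
- The acid may lose CO2 after protonation at C-alpha before it is activated.
- The activated carboxyl may be captured by the ortho benzyloxy oxygen of ring E, with loss of benzyl and lactone closure.
- The electron-rich rings may be trifluoroacetylated.
- E/Z equilibration may be too slow.

The fallback gives up ring closure and joins the two finished halves at C3. It sets out from 6.
- Compound 6 is borylated (B2pin2, KOAc, PdCl2(dppf), dioxane, 90 °C) to 5,7-bis(benzyloxy)-2-[4-(benzyloxy)-3-(4,4,5,5-tetramethyl-1,3,2-dioxaborolan-2-yl)phenyl]-4H-chromen-4-one F1.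
- In parallel, commercial 2'-hydroxy-4',6'-dimethoxyacetophenone and 4-(benzyloxy)benzaldehyde are condensed (KOH, EtOH) to (E)-3-[4-(benzyloxy)phenyl]-1-(2-hydroxy-4,6-dimethoxyphenyl)prop-2-en-1-one F2.
- F2 is cyclised (catalytic I2, DMSO, 130 °C) to 2-[4-(benzyloxy)phenyl]-5,7-dimethoxy-4H-chromen-4-one F3.
- F3 is lithiated at C3 and iodinated (LiN(iPr)2, THF, −78 °C, then I2) to 2-[4-(benzyloxy)phenyl]-3-iodo-5,7-dimethoxy-4H-chromen-4-one F4.
- Suzuki–Miyaura coupling of F1 and F4 (Pd(OAc)2, SPhos, K3PO4, toluene–H2O, 90 °C) comes back to the route at 16.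

**Step 11.**
- The C7 methoxy group may be cleaved as well.
- Cleavage at C5 may stay incomplete.
- Released benzyl cations may re-alkylate the phloroglucinol rings.

The fallback separates the two kinds of ether cleavage. It sets out from 16. Hydrogenolysis (H2, Pd/C, THF–MeOH, rt) removes the four benzyl groups without cations and should give 3-[5-(5,7-dihydroxy-4-oxo-4H-chromen-2-yl)-2-hydroxyphenyl]-2-(4-hydroxyphenyl)-5,7-dimethoxy-4H-chromen-4-one F5. Its peri methoxy group alone is then cleaved by chelation (AlCl3, MeCN, 60 °C; then dilute HCl), which comes back to the route at 17.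

**Further compounds**
F0 | step 8 | none | none
F1 | step 10 | 5,7-bis(benzyloxy)-2-[4-(benzyloxy)-3-(4,4,5,5-tetramethyl-1,3,2-dioxaborolan-2-yl)phenyl]-4H-chromen-4-one | CC1(C)OB(OC1(C)C)c1cc(-c2cc(=O)c3c(OCc4ccccc4)cc(OCc4ccccc4)cc3o2)ccc1OCc1ccccc1
F2 | step 10 | (E)-3-[4-(benzyloxy)phenyl]-1-(2-hydroxy-4,6-dimethoxyphenyl)prop-2-en-1-one | COc1cc(O)c(C(=O)/C=C/c2ccc(OCc3ccccc3)cc2)c(OC)c1
F3 | step 10 | 2-[4-(benzyloxy)phenyl]-5,7-dimethoxy-4H-chromen-4-one | COc1cc(OC)c2c(=O)cc(-c3ccc(OCc4ccccc4)cc3)oc2c1
F4 | step 10 | 2-[4-(benzyloxy)phenyl]-3-iodo-5,7-dimethoxy-4H-chromen-4-one | COc1cc(OC)c2c(=O)c(I)c(-c3ccc(OCc4ccccc4)cc3)oc2c1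
F5 | step 11 | 3-[5-(5,7-dihydroxy-4-oxo-4H-chromen-2-yl)-2-hydroxyphenyl]-2-(4-hydroxyphenyl)-5,7-dimethoxy-4H-chromen-4-one | COc1cc(OC)c2c(=O)c(-c3cc(-c4cc(=O)c5c(O)cc(O)cc5o4)ccc3O)c(-c3ccc(O)cc3)oc2c1
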